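**Retrosynthetic overview**
Numbering (3,7-dioxabicyclo[3.3.0]octane): C1 carbinol bridgehead, C2 (syringyl), O3, C4, C5 (CH bridgehead), C6 (guaiacyl), O7, C8. Ring A = C1–C5–C6–O7–C8 and ring B = C1–C2–O3–C4–C5.
Ring B is closed last. The C1–C2 bond comes from a Norrish–Yang cyclisation of a ring A ketone (C1=O) that carries C5–C4H2–O3–CH2–aryl, and this one event sets both C1 and C2.
The C5–C4 bond comes from alkoxymethylation of a regiodefined C5=C1 enol silane, anti to the C6 aryl group.
The C6–aryl bond comes from a Heck arylation of the four-carbon furanoid glycal O7–C6H=C5H–C1H(OTBS)–C8H2 with a protected 4-iodoguaiacol. Ring A is bought as (R)-3-hydroxy-γ-butyrolactone and is never opened.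
Enabling feature: in ring A, C6 is bonded to O7 and stands 1,3 to the oxygen-bearing C1. This O7–C6–C5–C1(O) array maps onto an allylically oxygenated enol ether, so aryl-palladium goes to C6 anti to the C1 oxygen, and hydride loss from C1 leaves C1 at the ketone level and C5 nucleophilic.

Key step: step 5

Assumption: the anomeric carbons of 3 and 4 are epimer mixtures and are written without configuration, because step 3 erases them.

Step 1
Reactants: 1 (R)-3-hydroxy-γ-butyrolactone
Product: 2 (R)-4-[(tert-butyldimethylsilyl)oxy]dihydrofuran-2(3H)-one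
Conditions: TBSCl, imidazole, CH2Cl2, 0 °C to rt
Reagents that add atoms: tert-butyldimethylsilyl chloride, CC(C)(C)[Si](C)(C)Cl
Why: Imidazole-promoted O-silylation of a secondary alcohol is mild enough to avoid β-elimination to the butenolide and leaves the bought stereocentre (the later C1) untouched.

Step 2
Reactants: 2 (R)-4-[(tert-butyldimethylsilyl)oxy]dihydrofuran-2(3H)-one
Product: 3 (4R)-4-[(tert-butyldimethylsilyl)oxy]tetrahydrofuran-2-ol (both anomers)
Conditions: i-Bu2AlH (1.1 equiv), CH2Cl2, −78 °C; MeOH, aq. KNaC4H4O6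
Reagents that add atoms: none
Why: Partial reduction of a γ-lactone with i-Bu2AlH should stop at the lactol because the aluminium hemiacetal is stable at −78 °C, and the new anomeric centre does not matter since step 3 erases it.

Step 3
Reactants: 3 (4R)-4-[(tert-butyldimethylsilyl)oxy]tetrahydrofuran-2-ol
Product: 5 (R)-tert-butyl[(2,3-dihydrofuran-3-yl)oxy]dimethylsilane, via anomeric mesylate 4 (not isolated)
Conditions: MsCl, Et3N, CH2Cl2, −40 °C to reflux
Reagents that add atoms: methanesulfonyl chloride, CS(=O)(=O)Cl (its atoms are kept only in 4)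
Why: Mesylation of a 2-deoxy lactol followed by amine-induced elimination (glycal synthesis by dehydration of a 2-deoxy furanose) should give the enol ether, and the basic medium protects the acid-labile allylic silyl ether from loss of silanol.

Step 4
Reactants: 6 4-iodo-2-methoxyphenol
Product: 7 (4-iodo-2-methoxyphenoxy)triisopropylsilane
Conditions: TIPSCl, imidazole, DMF, rt
Reagents that add atoms: triisopropylsilyl chloride, CC(C)[Si](Cl)(C(C)C)C(C)C
Why: Standard phenol silylation gives a bulky aryl silyl ether that should survive the amine base, the Lewis acid and the irradiation, and that falls to fluoride at the end.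

Step 5
Reactants: 5 (R)-tert-butyl[(2,3-dihydrofuran-3-yl)oxy]dimethylsilane; 7 (4-iodo-2-methoxyphenoxy)triisopropylsilane
Product: 8 (S)-tert-butyl({5-[3-methoxy-4-(triisopropylsilyloxy)phenyl]-2,5-dihydrofuran-3-yl}oxy)dimethylsilane
Conditions: Pd(OAc)2 (10 mol %), AsPh3 (20 mol %), n-Bu3N, DMF, 60 °C
Reagents that add atoms: none
Why: Zerovalent palladium formed in situ from Pd(OAc)2 inserts into the C–I bond of 7, the arylpalladium iodide adds syn across the polarised C6=C5 enol ether of 5 with the aryl group on C6 and palladium on C5, and syn β-hydride elimination of the C1–H releases enol silane 8 while n-Bu3N takes up HI. The closest known reaction type is the Mizoroki–Heck C-arylation of 3-O-silylated furanoid glycals with aryl iodides, the standard entry to 2-deoxy C-aryl furanosides. No ring is closed; ring A is carried through intact. The new C6 stereocentre is controlled by the silyloxy group on C1, the only substituent on the flat ring: palladium and aryl approach the opposite face, which gives (S)-C6 from (R)-5 while the C1 stereocentre is spent (1,3-chirality transfer). The step needs regioselective addition, secured by O7, which directs the aryl group to the carbon it is bonded to, and a single direction of elimination, secured by the syn rule, since after syn addition C6–H lies anti to palladium and C1–H is the only syn β-hydrogen. One operation thus makes the aryl–C6 bond, sets C6, raises C1 to the ketone level without an oxidant and leaves C5 as the only nucleophilic α-carbon, which is what steps 10 and 11 draw on.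

Step 6
Reactants: 9 syringaldehyde (4-hydroxy-3,5-dimethoxybenzaldehyde)
Product: 10 3,5-dimethoxy-4-(triisopropylsilyloxy)benzaldehyde
Conditions: TIPSCl, imidazole, DMAP (cat.), DMF, 40 °C
Reagents that add atoms: triisopropylsilyl chloride, CC(C)[Si](Cl)(C(C)C)C(C)C
Why: Phenol silylation, helped by DMAP and gentle heating for the doubly ortho-substituted phenol, gives the same base-tolerant and fluoride-labile protection as in 7.

Step 7
Reactants: 10 3,5-dimethoxy-4-(triisopropylsilyloxy)benzaldehyde
Product: 11 [3,5-dimethoxy-4-(triisopropylsilyloxy)phenyl]methanol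
Conditions: NaBH4, MeOH, 0 °C
Reagents that add atoms: none
Why: Borohydride reduction of an aromatic aldehyde is chemoselective and leaves the aryl silyl ether alone.

Step 8
Reactants: 11 [3,5-dimethoxy-4-(triisopropylsilyloxy)phenyl]methanol
Product: 12 {2,6-dimethoxy-4-[(methylthiomethoxy)methyl]phenoxy}triisopropylsilane
Conditions: NaH, MeSCH2Cl, NaI (cat.), THF, 0 °C to rt
Reagents that add atoms: chloromethyl methyl sulfide, CSCCl
Why: Williamson-type O-alkylation with iodide catalysis is the usual way to methylthiomethyl ethers of benzylic alcohols, and the hindered triisopropylsilyl ether should resist silyl transfer under these conditions.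

Step 9
Reactants: 12 {2,6-dimethoxy-4-[(methylthiomethoxy)methyl]phenoxy}triisopropylsilane
Product: 13 {4-[(chloromethoxy)methyl]-2,6-dimethoxyphenoxy}triisopropylsilane
Conditions: SO2Cl2, CH2Cl2, −78 to 0 °C; evaporate, use crude
Reagents that add atoms: sulfuryl chloride, O=S(=O)(Cl)Cl
Why: Chlorinolysis of the O,S-acetal is the standard route to substituted benzyl chloromethyl ethers, since sulfur is attacked far faster than the arene at low temperature and the other products are volatile.

Step 10
Reactants: 8 (S)-tert-butyl({5-[3-methoxy-4-(triisopropylsilyloxy)phenyl]-2,5-dihydrofuran-3-yl}oxy)dimethylsilane; 13 {4-[(chloromethoxy)methyl]-2,6-dimethoxyphenoxy}triisopropylsilane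
Product: 14 (4R,5S)-4-({[3,5-dimethoxy-4-(triisopropylsilyloxy)benzyl]oxy}methyl)-5-[3-methoxy-4-(triisopropylsilyloxy)phenyl]dihydrofuran-3(2H)-one
Conditions: ZnBr2 (20 mol %), 2,6-di-tert-butylpyridine, CH2Cl2, −40 to 0 °C
Reagents that add atoms: none
Why: In this Mukaiyama-type α-alkoxymethylation ZnBr2 ionises 13 at the acetal carbon, and the cation is attacked only by C5 of the regiodefined enol silane from the face anti to the neighbouring C6 aryl group, so that C5 is set trans to C6 (R), the arrangement also favoured at equilibrium.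

Step 11
Reactants: 14 (4R,5S)-4-({[3,5-dimethoxy-4-(triisopropylsilyloxy)benzyl]oxy}methyl)-5-[3-methoxy-4-(triisopropylsilyloxy)phenyl]dihydrofuran-3(2H)-one
Product: 15 (1S,2R,5R,6S)-2-[3,5-dimethoxy-4-(triisopropylsilyloxy)phenyl]-6-[3-methoxy-4-(triisopropylsilyloxy)phenyl]-3,7-dioxabicyclo[3.3.0]octan-1-ol
Conditions: hν (medium-pressure Hg lamp, Pyrex filter), degassed benzene, rt
Reagents that add atoms: none
Why: In this Norrish–Yang cyclisation, a reaction type established for 4-(benzyloxymethyl)tetrahydrofuran-3-ones, the excited C1 ketone has no γ-hydrogen on this side because the γ-atom is O3, so it abstracts a benzylic δ-hydrogen through a seven-membered transition state and radical–radical C1–C2 coupling closes the five-membered ring B, the C5–C4–O3 tether allowing bonding only on the ketone face cis to C4 (cis fusion, C1–OH on the convex face, S) and the aryl group turning outward to the exo position (C2, R).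

Step 12
Reactants: 15 (1S,2R,5R,6S)-2-[3,5-dimethoxy-4-(triisopropylsilyloxy)phenyl]-6-[3-methoxy-4-(triisopropylsilyloxy)phenyl]-3,7-dioxabicyclo[3.3.0]octan-1-ol
Product: 16 fraxiresinol, (1S,2R,5R,6S)-2-(4-hydroxy-3,5-dimethoxyphenyl)-6-(4-hydroxy-3-methoxyphenyl)-3,7-dioxabicyclo[3.3.0]octan-1-ol
Conditions: n-Bu4NF, AcOH, THF, 0 °C
Reagents that add atoms: none
Why: Fluoride cleaves both aryl silyl ethers quickly, and the acetic acid buffer keeps free phenoxides from opening the benzylic C2–O3 and C6–O7 bonds through quinone methides, so no stereocentre should be scrambled.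

**Compound list**
1 | (R)-3-hydroxy-γ-butyrolactone | O=C1C[C@@H](O)CO1 | starting material
2 | (R)-4-[(tert-butyldimethylsilyl)oxy]dihydrofuran-2(3H)-one | O=C1C[C@@H](O[Si](C)(C)C(C)(C)C)CO1 | intermediate
3 | (4R)-4-[(tert-butyldimethylsilyl)oxy]tetrahydrofuran-2-ol, both anomers | OC1C[C@@H](O[Si](C)(C)C(C)(C)C)CO1 | intermediate
4 | (4R)-4-[(tert-butyldimethylsilyl)oxy]tetrahydrofuran-2-yl methanesulfonate (anomeric mesylate, not isolated) | CS(=O)(=O)OC1C[C@@H](O[Si](C)(C)C(C)(C)C)CO1 | intermediate
5 | (R)-tert-butyl[(2,3-dihydrofuran-3-yl)oxy]dimethylsilane (furanoid glycal) | C1=C[C@@H](O[Si](C)(C)C(C)(C)C)CO1 | intermediate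
6 | 4-iodo-2-methoxyphenol | COc1cc(I)ccc1O | starting material
7 | (4-iodo-2-methoxyphenoxy)triisopropylsilane | COc1cc(I)ccc1O[Si](C(C)C)(C(C)C)C(C)C | intermediate
8 | (S)-tert-butyl({5-[3-methoxy-4-(triisopropylsilyloxy)phenyl]-2,5-dihydrofuran-3-yl}oxy)dimethylsilane | COc1cc([C@@H]2C=C(O[Si](C)(C)C(C)(C)C)CO2)ccc1O[Si](C(C)C)(C(C)C)C(C)C | intermediate
9 | syringaldehyde | COc1cc(C=O)cc(OC)c1O | starting material
10 | 3,5-dimethoxy-4-(triisopropylsilyloxy)benzaldehyde | COc1cc(C=O)cc(OC)c1O[Si](C(C)C)(C(C)C)C(C)C | intermediate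
11 | [3,5-dimethoxy-4-(triisopropylsilyloxy)phenyl]methanol | COc1cc(CO)cc(OC)c1O[Si](C(C)C)(C(C)C)C(C)C | intermediate
12 | {2,6-dimethoxy-4-[(methylthiomethoxy)methyl]phenoxy}triisopropylsilane | COc1cc(COCSC)cc(OC)c1O[Si](C(C)C)(C(C)C)C(C)C | intermediate
13 | {4-[(chloromethoxy)methyl]-2,6-dimethoxyphenoxy}triisopropylsilane | COc1cc(COCCl)cc(OC)c1O[Si](C(C)C)(C(C)C)C(C)C | intermediate
14 | (4R,5S)-4-({[3,5-dimethoxy-4-(triisopropylsilyloxy)benzyl]oxy}methyl)-5-[3-methoxy-4-(triisopropylsilyloxy)phenyl]dihydrofuran-3(2H)-one (aryl and side chain trans) | COc1cc([C@@H]2[C@@H](COCc3cc(OC)c(O[Si](C(C)C)(C(C)C)C(C)C)c(OC)c3)C(=O)CO2)ccc1O[Si](C(C)C)(C(C)C)C(C)C | intermediate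
15 | bis(triisopropylsilyl) ether of fraxiresinol, (1S,2R,5R,6S), both aryl groups exo, cis-fused | COc1cc([C@H]2OC[C@]3(O)[C@@H](c4cc(OC)c(O[Si](C(C)C)(C(C)C)C(C)C)c(OC)c4)OC[C@H]23)ccc1O[Si](C(C)C)(C(C)C)C(C)C | intermediate
16 | fraxiresinol, (1S,2R,5R,6S) | COc1cc([C@H]2OC[C@]3(O)[C@@H](c4cc(OC)c(O)c(OC)c4)OC[C@H]23)ccc1O | target

**Count and risks**
Total step count: 12. Longest linear sequence: 7 steps (1, 2, 3, 5, 10, 11, 12, or equally 6, 7, 8, 9, 10, 11, 12).

**Risk 1, step 11.**
- What may go wrong: α-cleavage of the excited ketone toward the oxygen-bearing C8, quenching of the excited state by charge transfer from the electron-rich arenes, and poor exo/endo selection at C2 when the biradical closes.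
- Fallback: it sets out from 8 and 10 and comes back at 15. The same C1–C2 bond is closed reductively in the ground state.
- Route: 8 is hydroxymethylated as described under risk 2 to hydroxymethyl ketone F6. F6 is condensed with aldehyde 10 and benzotriazole (TsOH cat., molecular sieves, toluene) to the N-(α-alkoxybenzyl)benzotriazole F8. SmI2 in THF then cleaves the C–N bond reductively, and the α-alkoxybenzyl samarium species adds to the ketone in a 5-exo Barbier-type closure. The same tether control fixes C1 and the same exo preference fixes C2, giving 15.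

**Risk 2, step 10.**
- What may go wrong: Lewis-acid opening of the doubly activated C6–O7 bond with erosion of configuration at C6, ionisation of 13 at its benzylic carbon instead of the acetal carbon, and protodesilylation of 8.
- Fallback: it sets out from 8 and 11 and comes back at 14. C4 is introduced as formaldehyde under water-tolerant catalysis, and O3 is benzylated afterwards.
- Route: 8 with aqueous formaldehyde and Yb(OTf)3 in THF should give hydroxymethyl ketone F6, trans as before. Alcohol 11 with Cl3CCN and DBU (cat.) gives trichloroacetimidate F7. F6 and F7 with La(OTf)3 (cat.) in toluene give 14.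

**Risk 3, step 5.**
- What may go wrong: loss of silanol from 5 with aromatisation to furan at 60 °C, incomplete facial discrimination by the single silyloxy group, and re-addition of palladium hydride with migration of the double bond.
- Fallback: it sets out from 13 and 7 and comes back at 14. The aryl–C6 bond is made by polar substitution at an anomeric centre instead of by carbopalladation, with the C4 arm put in first.
- Route: bought (S)-3-hydroxy-γ-butyrolactone F1 is converted with i-Pr2NLi (2.2 equiv, THF, −78 °C) into its dianion and alkylated with 13 anti to the alkoxide (Fráter–Seebach-type alkylation) to trans lactone F2.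
- i-Bu2AlH then gives lactol F3, and PhSO2H with CaCl2 gives anomeric phenyl sulfone F4.
- The arylzinc reagent made from 7 (i-PrMgCl·LiCl, then ZnBr2) replaces the sulfinate through the ring oxocarbenium ion. It enters trans to the C5 side chain and cis to the C1 oxygen, giving aryl tetrahydrofuranol F5.
- Dess–Martin oxidation erases the C1 carbinol centre and gives 14.

**Further compounds**
F1 | step 5 | (S)-3-hydroxy-γ-butyrolactone (bought) | O=C1C[C@H](O)CO1
F2 | step 5 | (3S,4S)-3-({[3,5-dimethoxy-4-(triisopropylsilyloxy)benzyl]oxy}methyl)-4-hydroxydihydrofuran-2(3H)-one (trans) | O=C1[C@@H](COCc2cc(OC)c(O[Si](C(C)C)(C(C)C)C(C)C)c(OC)c2)[C@H](O)CO1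
F3 | step 5 | lactol of F2, both anomers | OC1[C@@H](COCc2cc(OC)c(O[Si](C(C)C)(C(C)C)C(C)C)c(OC)c2)[C@H](O)CO1
F4 | step 5 | anomeric phenyl sulfone from F3, both anomers | O=S(=O)(c1ccccc1)C2[C@@H](COCc3cc(OC)c(O[Si](C(C)C)(C(C)C)C(C)C)c(OC)c3)[C@H](O)CO2
F5 | step 5 | (3S,4S,5S)-4-({[3,5-dimethoxy-4-(triisopropylsilyloxy)benzyl]oxy}methyl)-5-[3-methoxy-4-(triisopropylsilyloxy)phenyl]tetrahydrofuran-3-ol | COc1cc([C@@H]2[C@@H](COCc3cc(OC)c(O[Si](C(C)C)(C(C)C)C(C)C)c(OC)c3)[C@H](O)CO2)ccc1O[Si](C(C)C)(C(C)C)C(C)C
F6 | step 10 | (4R,5S)-4-(hydroxymethyl)-5-[3-methoxy-4-(triisopropylsilyloxy)phenyl]dihydrofuran-3(2H)-one | COc1cc([C@@H]2[C@@H](CO)C(=O)CO2)ccc1O[Si](C(C)C)(C(C)C)C(C)C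
F7 | step 10 | 3,5-dimethoxy-4-(triisopropylsilyloxy)benzyl 2,2,2-trichloroacetimidate | COc1cc(COC(=N)C(Cl)(Cl)Cl)cc(OC)c1O[Si](C(C)C)(C(C)C)C(C)C
F8 | step 11 | N-(α-alkoxybenzyl)benzotriazole from F6, 10 and benzotriazole, both epimers at the new carbon | COc1cc([C@@H]2[C@@H](COC(c3cc(OC)c(O[Si](C(C)C)(C(C)C)C(C)C)c(OC)c3)n3nnc4ccccc43)C(=O)CO2)ccc1O[Si](C(C)C)(C(C)C)C(C)C
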